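(Readings and results were computed for substances that don't exist; noise was put on by code.)

The reading is due at 50 min, 20.0 min after the substrate has stopped running into the reagent, and the cedar run, which is this same flask, has been followed up to 20.0 min.

- cedar: substrate 0.10 M (fed, over 30 min); reagent 0.080 M; the very flask that is asked about, followed so far
- flask: substrate 0.10 M (fed, over 30 min); reagent 0.0800 M; time 50 min

* amount of substrate at 50 min, in percent of the substrate charged
* amount of first product at 50 min, in percent of the substrate charged
* amount of double product at 50 min, in percent of the substrate charged
* amount of tris adduct at 50 min, in percent of the substrate charged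

- cedar (time / min: substrate / %, first product / %): 1.50: 5.1, 0; 4.00: 13.8, 3.2; 8.00: 26.2, 2.6; 20.0: 59.8, 5.2

(scatter of a reading: 1 percentage point)

- percentages count the whole charge, also what has not yet gone in

I read the substrate column of the cedar run against what the feed has delivered. At 1.50 min the feed has delivered 5.00% and I find 5.1%; at 4.00 min, 13.3% and 13.8%; at 8.00 min, 26.7% and 26.2%. These gaps are within a scatter of 1 percentage point. The last row has 66.7% fed and 59.8% found, a gap of 6.9 points.

That gap is substrate lost. I divide it by the fed share summed over time, 6.67 min, and by the charged [reagent], which gives 0.129 L mol⁻¹ min⁻¹. I call this reading the loss constant: the share of the substrate fed so far that is lost per minute, per unit of [reagent]. The same row holds 5.2% first product; if the rest of the gap took two reagents each, each substrate lost costs 1.24 reagent.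

In my first round I hold [reagent] at its charge, a pseudo-first-order loss of 0.0103 min⁻¹, and that round gives this flask 70.0% substrate at 50 min. That loss would bring the reagent down to 53.4% of its charge. So I go round again with the mean of start and end, 0.00790 min⁻¹, and my figure is 76.0%.

The forecast gives 75% substrate, 15% first product, 8% double product and 2% tris adduct, and adds: “The split among later products is the uncertain part.”

At 50.0 min the flask holds 75.6% substrate, 15.9% first product, 8.02% double product and 0.424% tris adduct, each inside the forecast's range.

    substrate + reagent → first product + by-product (k = 0.130 L mol⁻¹ min⁻¹)
    reagent + first product → double product + by-product (k = 0.380 L mol⁻¹ min⁻¹)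
    reagent + double product → tris adduct + by-product (k = 0.0640 L mol⁻¹ min⁻¹)
    reagent + tris adduct → tetra adduct + by-product (k = 0.180 L mol⁻¹ min⁻¹)

The reagent of this flask stands at 58.2% of its own charge at 50.0 min. With that end value in the mean, the loss constant gives 0.00815 min⁻¹ and 75.4% substrate for this flask. The neighbour charged with 0.32 M reagent stands at 58.5% of its own charge at the same time, so the constant gives it 0.0326 min⁻¹ and 33.2%; that neighbour holds 34.4% substrate at 50.0 min.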